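The cyclohexane ring is closed last among the carbon–carbon bonds. An intact three-carbon unit is stitched between the benzylic carbon C5 and the ring carbon C8a, the two atoms that flank C4a of the hetero ring. The precursor is a fully substituted pyridine that carries a nonyl chain on C4a and an enantiopure p-tolylsulfinyl group on C8a. In one flask the sulfinyl oxygen directs lithiation of C5 and fixes the face on which 1-chloro-3-iodopropane enters (C5–C6, stereocentre). Sulfoxide–lithium exchange then turns C8a into a carbanion that displaces chloride (C8–C8a) and expels the auxiliary. N-Oxidation, hydrolysis at C4 and N–O methylation finish the N-methoxy-4-pyridone.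

Key step: step 3

Numbering: C2 to C8a are the quinoline positions of the target and denote the same atoms in every precursor. Compound names use pyridine numbering where the carbocycle is still open.

Assumption: the sense of 1,4-induction is taken from the chelate model (lithium held by the sulfinyl oxygen, p-tolyl group over the opposite face, electrophile entering on the lithium side). By this model the (S)-sulfoxide gives (5R). If the sense proved opposite, the enantiomeric sulfinate would be used in step 2.

Step 1
Reactants: 1 (3,4-dimethoxypyridin-2-yl)methanol; 2 1-iodononane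
Product: 3 (3,4-dimethoxy-5-nonylpyridin-2-yl)methanol
Conditions: mesityllithium (2,4,6-Me3C6H2Li, 2.3 equiv), THF, −20 °C to rt; then 2, 0 °C to rt
Reagents that add atoms: none
Why: Directed ortho-metalation, in which the 4-methoxy group steers the hindered, non-nucleophilic aryllithium base to pyridine C5 (the later C4a; C3 is blocked and the CH2OLi group is shielded from lateral deprotonation by its own charge), followed by SN2 alkylation of the aryllithium by the primary iodide.

Step 2
Reactants: 3 (3,4-dimethoxy-5-nonylpyridin-2-yl)methanol; 4 (1R,2S,5R)-menthyl (S)-4-methylbenzenesulfinate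
Product: 5 {3,4-dimethoxy-6-[(S)-4-methylbenzenesulfinyl]-5-nonylpyridin-2-yl}methanol
Conditions: n-BuLi, Me2NCH2CH2OH, hexane–toluene, −20 °C; then added to 4 (excess) in THF, −78 °C
Reagents that add atoms: none
Why: The n-BuLi/lithium aminoalkoxide superbase lithiates the only ring C–H left (alpha to nitrogen, the later C8a) rather than the side chains, and the Andersen sulfoxide synthesis then replaces mentholate at sulfur with inversion to give the (S)-sulfoxide.

Step 3
Reactants: 5 {3,4-dimethoxy-6-[(S)-4-methylbenzenesulfinyl]-5-nonylpyridin-2-yl}methanol; 6 1-chloro-3-iodopropane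
Product: 9 [(5R)-3,4-dimethoxy-5-octyl-5,6,7,8-tetrahydroquinolin-2-yl]methanol, via chloroalkyl sulfoxide 7 (not isolated), via 6-lithiopyridine 8 (not isolated)
Conditions: LDA (2.1 equiv), THF, −78 °C; 6 (1.1 equiv), −78 °C; t-BuLi (3.3 equiv), −78 °C to rt
Reagents that add atoms: none
Why: LDA first makes the lithium alkoxide and then removes a C5 proton of the nonyl chain, the position made acidic and reachable by the neighbouring sulfinyl oxygen (complex-induced lateral lithiation), while the charge of the CH2OLi group keeps its own methylene from being deprotonated. The benzylic lithium sits in a six-membered C–Li···O–S chelate with the octyl chain turned toward the smaller 4-methoxy side and the p-tolyl group over one face, so the iodide end of 6 (SN2, iodide leaves far faster than chloride) should enter on the lithium-bearing face and the (S)-sulfoxide should set (5R) by 1,4-induction, the known behaviour of ortho-sulfinyl benzylic carbanions. tert-Butyllithium first turns the liberated amine back into amide, so that nothing can protonate the next carbanion, and then attacks sulfur (sulfoxide–lithium exchange) to release the better stabilised 2-pyridyl anion rather than the tolyl anion. This carbanion at C8a displaces chloride in a Parham-type cycloalkylation, a 6-exo-tet closure of the carbocycle. The closest known reaction types are remote-sulfoxide-controlled benzylic alkylation, desulfinylation with tert-butyllithium and the Parham cyclisation, here run one after the other in one flask. Once the sulfinyl group has left, C5–H is no longer acidic, so the stereocentre is safe in the rest of the step and later.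

Step 4
Reactants: 9 [(5R)-3,4-dimethoxy-5-octyl-5,6,7,8-tetrahydroquinolin-2-yl]methanol
Product: 10 (5R)-2-(hydroxymethyl)-3,4-dimethoxy-5-octyl-5,6,7,8-tetrahydroquinoline 1-oxide
Conditions: mCPBA, CH2Cl2, 0 °C to rt
Reagents that add atoms: 3-chloroperoxybenzoic acid, OOC(=O)c1cccc(Cl)c1
Why: Peracid N-oxidation of an electron-rich pyridine, in a molecule that holds no other oxidisable group and whose C5 centre is not involved.

Step 5
Reactants: 10 (5R)-2-(hydroxymethyl)-3,4-dimethoxy-5-octyl-5,6,7,8-tetrahydroquinoline 1-oxide
Product: 11 (5R)-1-hydroxy-2-(hydroxymethyl)-3-methoxy-5-octyl-5,6,7,8-tetrahydroquinolin-4(1H)-one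
Conditions: 2 M aq HCl, reflux
Reagents that add atoms: water, O
Why: Acid hydrolysis by addition–elimination, selective because in the O-protonated N-oxide only the 4-methoxy group is conjugated with the ring nitrogen (a vinylogous imidate), so water displaces methanol at C4 while the 3-methoxy group and the beta-attached C5 centre stay untouched.

Step 6
Reactants: 11 (5R)-1-hydroxy-2-(hydroxymethyl)-3-methoxy-5-octyl-5,6,7,8-tetrahydroquinolin-4(1H)-one
Product: 12 (5R)-2-(hydroxymethyl)-1,3-dimethoxy-5-octyl-5,6,7,8-tetrahydroquinolin-4(1H)-one
Conditions: MeI, K2CO3, DMF, rt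
Reagents that add atoms: iodomethane, CI
Why: SN2 O-alkylation of a cyclic vinylogous hydroxamate, whose anion carries its charge mainly on the N–O oxygen (the site at which 1-hydroxypyridones and 1-hydroxyquinolones are alkylated), with a base too weak to deprotonate the primary alcohol.

Compound list
1 | (3,4-dimethoxypyridin-2-yl)methanol | COc1ccnc(CO)c1OC | starting material
2 | 1-iodononane | CCCCCCCCCI | starting material
3 | (3,4-dimethoxy-5-nonylpyridin-2-yl)methanol | CCCCCCCCCc1cnc(CO)c(OC)c1OC | intermediate
4 | (1R,2S,5R)-menthyl (S)-4-methylbenzenesulfinate | C[C@@H]1CC[C@H]([C@@H](C1)O[S@](=O)c2ccc(C)cc2)C(C)C | starting material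
5 | {3,4-dimethoxy-6-[(S)-4-methylbenzenesulfinyl]-5-nonylpyridin-2-yl}methanol | Cc1ccc(cc1)[S@](=O)c1nc(CO)c(OC)c(OC)c1CCCCCCCCC | intermediate
6 | 1-chloro-3-iodopropane | ClCCCI | starting material
7 | {5-[(4R)-1-chlorododecan-4-yl]-3,4-dimethoxy-6-[(S)-4-methylbenzenesulfinyl]pyridin-2-yl}methanol (lithium alkoxide in the flask, drawn as the alcohol) | CCCCCCCC[C@@H](c1c(OC)c(OC)c(CO)nc1[S@@](=O)c1ccc(C)cc1)CCCCl | intermediate
8 | lithium {5-[(4R)-1-chlorododecan-4-yl]-6-lithio-3,4-dimethoxypyridin-2-yl}methanolate | CCCCCCCC[C@@H](c1c(OC)c(OC)c(CO[Li])nc1[Li])CCCCl | intermediate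
9 | [(5R)-3,4-dimethoxy-5-octyl-5,6,7,8-tetrahydroquinolin-2-yl]methanol | CCCCCCCC[C@@H]1CCCc2nc(CO)c(OC)c(OC)c12 | intermediate
10 | (5R)-2-(hydroxymethyl)-3,4-dimethoxy-5-octyl-5,6,7,8-tetrahydroquinoline 1-oxide | CCCCCCCC[C@@H]1CCCc2c1c(OC)c(OC)c(CO)[n+]2[O-] | intermediate
11 | (5R)-1-hydroxy-2-(hydroxymethyl)-3-methoxy-5-octyl-5,6,7,8-tetrahydroquinolin-4(1H)-one | CCCCCCCC[C@@H]1CCCc2c1c(=O)c(OC)c(CO)n2O | intermediate
12 | (5R)-2-(hydroxymethyl)-1,3-dimethoxy-5-octyl-5,6,7,8-tetrahydroquinolin-4(1H)-one | CCCCCCCC[C@@H]1CCCc2c1c(=O)c(OC)c(CO)n2OC | target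

Total step count: 6. Longest linear sequence: 6.

Steps most likely to fail

Step 3.
- **What may go wrong:** The facial selectivity of the alkylation may be low, because an unactivated primary iodide reacts slowly and leaves the chelate time to loosen. The 2-pyridyl carbanion may be protonated before it can cyclise. The lithium amide in the flask may eliminate HCl from the side chain.
- **Fallback (from 5, back at 9):** The two bonds are made in separate, isolated steps and the ring is closed by palladium catalysis instead of carbanion chemistry.
  - LDA and allyl bromide, the kind of reactive electrophile for which this remote induction is best established, should give the allylated sulfoxide F1. Its minor diastereomer can be removed by chromatography.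
  - Sulfoxide–magnesium exchange with i-PrMgCl·LiCl followed by iodine should give the 6-iodopyridine F2.
  - 9-BBN-H (one extra equivalent for the hydroxyl group) should hydroborate the terminal alkene to the B-alkyl borane F3.
  - F3 is closed without isolation by an intramolecular B-alkyl Suzuki–Miyaura coupling (Pd(dppf)Cl2, Cs2CO3, THF–DMF–water) to 9.

Step 1.
- **What may go wrong:** Metalation may occur alpha to nitrogen, or the base may add to C6, instead of deprotonation next to the methoxy group. Alkylation of the hindered aryllithium may be slow.
- **Fallback (from 1 and 4, back at 5):** The order of events is reversed and the chain is built laterally. This bypasses steps 1 and 2 at the cost of one step.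
  - Alpha-lithiation of 1 (n-BuLi, Me2NCH2CH2OH) and reaction with 4 should give the sulfoxide F4.
  - LDA then lithiates the ring position between the sulfinyl and methoxy groups, two directing groups that cooperate, and iodomethane should give the 5-methyl sulfoxide F5.
  - Sulfinyl-directed lateral lithiation (LDA) and 1-iodooctane extend the methyl group to the nonyl chain of 5.

Step 6.
- **What may go wrong:** Competing methylation at the C4 oxygen would only regenerate 10 and lower the conversion to the N-methoxy isomer.
- **Fallback (from 10, back at 12):** The N–O methyl group is fixed first, where only one oxygen can react, and the carbonyl group is unveiled afterwards. This bypasses steps 5 and 6.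
  - Dimethyl sulfate (MeCN, rt) should give the 1,3,4-trimethoxypyridinium methyl sulfate F6.
  - Hydrolysis of F6 in aqueous Na2CO3/NaHCO3 buffer by addition–elimination at C4 should give 12.

Further compounds
F1 | step 3 | {5-[(4R)-dodec-1-en-4-yl]-3,4-dimethoxy-6-[(S)-4-methylbenzenesulfinyl]pyridin-2-yl}methanol | CCCCCCCC[C@@H](c1c(OC)c(OC)c(CO)nc1[S@@](=O)c1ccc(C)cc1)CC=C
F2 | step 3 | {5-[(4R)-dodec-1-en-4-yl]-6-iodo-3,4-dimethoxypyridin-2-yl}methanol | CCCCCCCC[C@@H](c1c(OC)c(OC)c(CO)nc1I)CC=C
F3 | step 3 | {5-[(4S)-1-(9-borabicyclo[3.3.1]nonan-9-yl)dodecan-4-yl]-6-iodo-3,4-dimethoxypyridin-2-yl}methanol (same spatial arrangement, descriptor changed by the boron) | CCCCCCCC[C@@H](c1c(OC)c(OC)c(CO)nc1I)CCCB1C2CCCC1CCC2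
F4 | step 1 | {3,4-dimethoxy-6-[(S)-4-methylbenzenesulfinyl]pyridin-2-yl}methanol | Cc1ccc(cc1)[S@](=O)c1nc(CO)c(OC)c(OC)c1
F5 | step 1 | {3,4-dimethoxy-5-methyl-6-[(S)-4-methylbenzenesulfinyl]pyridin-2-yl}methanol | Cc1ccc(cc1)[S@](=O)c1nc(CO)c(OC)c(OC)c1C
F6 | step 6 | (5R)-2-(hydroxymethyl)-1,3,4-trimethoxy-5-octyl-5,6,7,8-tetrahydroquinolin-1-ium methyl sulfate | CCCCCCCC[C@@H]1CCCc2c1c(OC)c(OC)c(CO)[n+]2OC.COS(=O)(=O)[O-]
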